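Take the ratio of E to L in the charge: 1.00 in the noon run, 4.00 in the midnight run, 2.00 in the flask. So the flask stands one doubling above noon and one below midnight.

| flask | L | G | E | D | remark | time |
|---|---|---|---|---|---|---|
| noon | 2 mM | 2 mM | 2 mM | 4.2 µM | run made earlier |  |
| midnight | 2 mM | 2 mM | 8 mM | 4.2 µM | run made earlier |  |
| spring | 2 mM | 2 mM | 4 mM | 6.3 µM | run made earlier |  |
| flask | 2.0 mM | 2.0 mM | 4.00 mM | 4.2 µM |  | 10 min |

noon run (percent of the L and G together charged)

| time / min | Z / % | G / % |
|---|---|---|
| 0.417 | 7.8 | 45.6 |
| 1.33 | 9.5 | 42.8 |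
| 2.50 | 11.0 | 43.3 |
| 3.00 | 11.1 | 41.9 |
| 5.00 | 8.1 | 42.6 |
| 6.00 | 10.5 | 41.6 |
| 8.00 | 9.3 | 42.5 |

midnight run (percent of the L and G together charged)

| time / min | Z / % | G / % |
|---|---|---|
| 0.417 | 14.6 | 41.3 |
| 1.33 | 16.0 | 38.4 |
| 2.50 | 15.7 | 37.8 |
| 3.00 | 15.6 | 37.9 |
| 5.00 | 16.6 | 37.2 |
| 6.00 | 15.6 | 37.5 |
| 8.00 | 16.8 | 37.1 |

spring run (percent of the L and G together charged)

| time / min | Z / % | G / % |
|---|---|---|
| 0.667 | 15.6 | 40.8 |
| 2.00 | 17.0 | 36.1 |
| 4.00 | 17.3 | 37.6 |
| 6.00 | 14.9 | 36.5 |
| 8.00 | 16.2 | 37.9 |

- D is single-handed; L and G are mirror images of each other, charged as a racemate, each of them at the stated concentration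
- steps that have been proposed: E + D + L -> D + Z; E + D + G -> D + Q; L <-> G; E -> J; 2 E -> X
- the reaction counts as stopped when no species that holds the L and G together changes by six tenths of a point or more over the second half of the time

- why nothing more happens at 10 min, or that something still does (no working catalyst is left / E has run out first / forward and back rates have come level / all of L has reacted / it is still moving)
- the Z standing at 10 min, as a percentage of the L and G together charged
- the G standing at 10 min, as a percentage of the L and G together charged

Turn the question round. For the flask to be still moving at 10 min, Z or G in those runs would have to keep shifting late. For E to be spare at the stop, more E would have to leave the level of Z unchanged.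

Test both. Replace each curve from 1.33 min on by its mean: Z 9.92% at noon, 16.1% at midnight. Check the error this makes. Over the last three readings against the three before, noon falls 1.2 percentage points and midnight rises 0.57 points. These go opposite ways, with a scatter of 1 point, so read no common drift in Z. G falls in both runs over the same readings, by 0.43 points at noon and 0.77 points at midnight, so these readings leave a small late fall of G open.

But midnight stands higher than noon, so read E as the limiting reagent. Halve the difference: 3.1 points. Call this the doubling gain, the points of Z won per doubling of E at 4.2 µM of D. Assume Z runs straight in the logarithm of E, as when E is lost mainly in pairs to X. Add one gain to noon: Z 13.0% in the flask. G goes the same way, from means of 42.4% and 37.7%. It loses 2.4 points per doubling, which gives 40.0%.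

The forecast names the same end, E has run out first, but with a lower Z, 12.3%, and a higher G, 40.5%, on the ground that “most E is being wasted”.

The flask ends thus: E has run out first. It holds Z 13.1% and G 39.6% at 10 min, with E at 0% of its charge.

    E + D + L → D + Z (k = 2.70 × 10⁶ L² mol⁻² s⁻¹)
    E + D + G → D + Q (k = 1.50 × 10⁶ L² mol⁻² s⁻¹)
    L ⇌ G (k = 0.00520 s⁻¹)
    E → J (k = 7.60 × 10⁻⁵ s⁻¹)
    2 E → X (k = 50.0 L mol⁻¹ s⁻¹)

Noon plus the doubling gain of 3.1 points gave 13.0% for the flask, a gap of 0.10 points from what it holds. Step down now to the neighbour, the same flask with 1.0 mM of E, which is 0.500 equiv to L and one doubling below noon. Subtract the gain from noon: Z 6.82%. Add the loss of G: 44.8%. At 10.0 min that neighbour holds Z 7.37% and G 44.2%, with E at 0% of its charge.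

The runs are simulated on assumed constants, and the scatter is random.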